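**Plan**
- Retrosynthesis: the two C6–O ester bonds are cut first, giving (2E,6E)-2,6-dimethylocta-2,6-dienedioic acid and two copies of one bicyclic amino alcohol. In each bicycle the C4–CH3 bond and then C7–C7a and C4a–C5 are cut, which takes the cyclopentane off a piperidinone.
- Enabling feature (each half numbered C1, N2, C3, C4, C4a, C5, C6, C7, C7a): C5–C6–C7(CH3) is a three-carbon bridge between C4a and C7a. With a ketone at C4 these are the α- and β-carbons of a six-membered enone, so the cyclopentane is the adduct of a methyl-trimethylenemethane unit.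
- Forward: the piperidinone ring comes from furfurylamine by aza-Achmatowicz ring expansion, and the cyclopentane from the palladium (3+2) cycloaddition. The C4 methyl then enters through the ketone and the C6 ketone is unmasked by ozonolysis. After reduction, two amino alcohols are joined to the geranyl-acetate-derived diacid in one twofold Mitsunobu reaction.
- Stereochemistry: a chiral phosphoramidite on palladium sets C7a and C4a (cis by ring constraint). C7 settles by equilibration next to the C6 ketone, and C4 comes from convex-face hydrogenation. C6 comes from convex-face hydride addition followed by SN2 inversion. Both E alkenes derive from geranyl acetate.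

Key step: step 6

Remark (convention): "convex face" means the face of the cis-fused bicycle that carries H-4a and H-7a; the other ring lies on the concave face.
Assumption: which antipode of the phosphoramidite gives the (4aR,7aS) adduct 11 is settled by a small-scale test; both antipodes are accessible from (R)- or (S)-BINOL.
Assumption: 11, 12, 14 and 16 are drawn as the C7 epimer with the methyl on the convex face; any C7 epimer is carried along and merges in step 10.

**Route**

Step 1
Reactants: 1 furfurylamine
Product: 2 methyl (furan-2-ylmethyl)carbamate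
Conditions: ClCO2Me, aq. NaOH, CH2Cl2, 0 °C
Reagents that add atoms: methyl chloroformate, COC(=O)Cl
Why: Schotten–Baumann N-acylation of a primary amine should proceed cleanly, and the methyl carbamate both enables the ring expansion of step 2 and is the latent N-methyl group.

Step 2
Reactants: 2 methyl (furan-2-ylmethyl)carbamate
Product: 4 methyl 2-hydroxy-5-oxo-5,6-dihydropyridine-1(2H)-carboxylate (racemic hemiaminal), via cis-enedione 3 (not isolated)
Conditions: mCPBA, CH2Cl2, 0 °C → rt
Reagents that add atoms: 3-chloroperoxybenzoic acid (mCPBA), OOC(=O)c1cccc(Cl)c1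
Why: In this aza-Achmatowicz rearrangement the peracid opens the 2-substituted furan to the cis-enedione, whose aldehyde is captured by the carbamate nitrogen to close the six-membered hemiaminal; its stereocentre is removed in step 3 and needs no control.

Step 3
Reactants: 4 methyl 2-hydroxy-5-oxo-5,6-dihydropyridine-1(2H)-carboxylate
Product: 5 methyl 3-oxo-3,6-dihydropyridine-1(2H)-carboxylate
Conditions: Et3SiH, TFA, CH2Cl2, −40 → 0 °C
Reagents that add atoms: none
Why: Ionic hydrogenation: acid ionises the hemiaminal to an N-acyliminium ion that the silane reduces at the iminium carbon, the usual deoxygenation of aza-Achmatowicz products, and the enone is not reduced at this temperature.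

Step 4
Reactants: 6 2-bromo-3-(trimethylsilyl)prop-1-ene; 7 acetaldehyde
Product: 9 3-[(trimethylsilyl)methyl]but-3-en-2-ol (racemic), via Grignard reagent 8 (not isolated)
Conditions: Mg, THF, rt; then CH3CHO, −78 → 0 °C; aq. NH4Cl
Reagents that add atoms: none
Why: Grignard formation from the vinyl bromide and 1,2-addition to the aldehyde is the standard entry to substituted 2-(silylmethyl)allyl alcohols; the carbinol centre is racemic, which does not matter because it becomes part of a planar allyl unit in step 6.

Step 5
Reactants: 9 3-[(trimethylsilyl)methyl]but-3-en-2-ol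
Product: 10 3-[(trimethylsilyl)methyl]but-3-en-2-yl acetate (racemic)
Conditions: Ac2O, pyridine, DMAP (cat.), CH2Cl2, 0 °C → rt
Reagents that add atoms: acetic anhydride, CC(=O)OC(C)=O
Why: DMAP-catalysed acetylation of a secondary allylic alcohol installs the ionisable leaving group under non-acidic conditions that the allylsilane tolerates.

Step 6
Reactants: 5 methyl 3-oxo-3,6-dihydropyridine-1(2H)-carboxylate; 10 3-[(trimethylsilyl)methyl]but-3-en-2-yl acetate
Product: 11 methyl (4aR,7S,7aS)-7-methyl-6-methylidene-4-oxooctahydro-2H-cyclopenta[c]pyridine-2-carboxylate (cis-fused, C7 methyl on the convex face)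
Conditions: Pd(dba)2 (5 mol %), BINOL-derived 2,5-bis(2-naphthyl)pyrrolidine phosphoramidite (10 mol %), toluene, 0 → 23 °C
Reagents that add atoms: none
Why: Zerovalent palladium carrying the phosphoramidite ionises allylic acetate 10 and the released acetate strips the silyl group, giving the zwitterionic methyl-trimethylenemethane palladium complex; its methyl-bearing carbon adds in Michael fashion to the enone β-carbon of 5 (the future C7a), and the resulting enolate attacks the cationic π-allylpalladium terminus through its α-carbon (the future C4a). This is the palladium-catalysed trimethylenemethane (3+2) cycloaddition to electron-poor alkenes, which is known for cyclic enones and for alkyl-substituted donors. The one new ring, the cyclopentane, closes by intramolecular enolate allylation (5-exo-type attack of C4a on the allyl terminus C5 with palladium leaving), and because the three-carbon bridge can only span one face of the six-membered ring the fusion is cis. The absolute configuration at C7a, and through the ring constraint at C4a, is set by the chiral ligand, which chooses the enone face in the Michael step; C7 is set in the same step relative to C7a, with the methyl expected on the convex face, and as it later sits α to the C6 ketone any epimer is corrected in step 10. The step needs 1,4- rather than 1,2-addition and bonding of the substituted donor terminus to C7a: the first follows from the soft carbon nucleophile meeting an unhindered β-carbon, the second from the inherent preference of alkyl-substituted trimethylenemethane complexes to react at the substituted carbon whichever regioisomeric precursor is used.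

Step 7
Reactants: 11 methyl (4aR,7S,7aS)-7-methyl-6-methylidene-4-oxooctahydro-2H-cyclopenta[c]pyridine-2-carboxylate
Product: 12 methyl (4R,4aR,7S,7aS)-4-hydroxy-4,7-dimethyl-6-methylideneoctahydro-2H-cyclopenta[c]pyridine-2-carboxylate
Conditions: MeMgBr, THF, −78 °C; aq. NH4Cl
Reagents that add atoms: methylmagnesium bromide, C[Mg]Br
Why: Grignard 1,2-addition to an N-acyl piperidin-3-one is routine and leaves the carbamate alone at low temperature; the reagent should enter from the convex face, away from the cyclopentane, so the new hydroxyl lies trans to H-4a (this centre is erased again in steps 9 and 10).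

Step 8
Reactants: 12 methyl (4R,4aR,7S,7aS)-4-hydroxy-4,7-dimethyl-6-methylideneoctahydro-2H-cyclopenta[c]pyridine-2-carboxylate
Product: 14 methyl (4R,4aR,7S,7aR)-4-hydroxy-4,7-dimethyl-6-oxooctahydro-2H-cyclopenta[c]pyridine-2-carboxylate, via ozonide 13 (not isolated)
Conditions: O3, CH2Cl2, −78 °C; then Me2S, −78 °C → rt
Reagents that add atoms: ozone, [O-][O+]=O
Why: Ozonolysis with reductive work-up cleaves the only C=C bond to unmask the C6 ketone, while the carbamate nitrogen and the tertiary alcohol are inert to ozone.

Step 9
Reactants: 14 methyl (4R,4aR,7S,7aR)-4-hydroxy-4,7-dimethyl-6-oxooctahydro-2H-cyclopenta[c]pyridine-2-carboxylate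
Product: 16 methyl (4aR,7S,7aR)-4,7-dimethyl-6-oxo-1,4a,5,6,7,7a-hexahydro-2H-cyclopenta[c]pyridine-2-carboxylate (C3=C4 enecarbamate), via sulfamate ester 15 (not isolated)
Conditions: Burgess reagent, THF, 23 → 60 °C
Reagents that add atoms: none
Why: Burgess dehydration is a syn (Ei) elimination through the sulfamate ester, and since the C4 oxygen is trans to H-4a the ring-fusion hydrogen cannot be reached, so the hydrogen should be taken from C3, whose loss gives the more substituted, nitrogen-conjugated C3=C4 alkene (Zaitsev-type preference).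

Step 10
Reactants: 16 methyl (4aR,7S,7aR)-4,7-dimethyl-6-oxo-1,4a,5,6,7,7a-hexahydro-2H-cyclopenta[c]pyridine-2-carboxylate
Product: 17 methyl (4R,4aS,7S,7aR)-4,7-dimethyl-6-oxooctahydro-2H-cyclopenta[c]pyridine-2-carboxylate
Conditions: H2 (1 atm), Pd/C (10 wt % Pd), EtOAc, rt; filter; then DBU (0.2 equiv), CH2Cl2, rt
Reagents that add atoms: none
Why: Heterogeneous hydrogenation of the trisubstituted enecarbamate should add hydrogen from the convex face, placing H-4 cis to H-4a and the C4 methyl on the cyclopentane side as in the target while palladium leaves the ketone alone, and the brief base treatment lets C7 (α to the ketone) settle as the more stable epimer with its methyl on the convex face, trans to C1.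

Step 11
Reactants: 17 methyl (4R,4aS,7S,7aR)-4,7-dimethyl-6-oxooctahydro-2H-cyclopenta[c]pyridine-2-carboxylate
Product: 19 (4R,4aS,6S,7S,7aR)-2,4,7-trimethyloctahydro-1H-cyclopenta[c]pyridin-6-ol (hydroxyl on the concave face), via hydroxy carbamate 18 (not isolated)
Conditions: LiAlH4, THF, −78 °C, then reflux; H2O/aq. NaOH work-up
Reagents that add atoms: none
Why: LiAlH4 should first reduce the ketone at low temperature by hydride delivery to the convex face, the concave face being screened by the piperidine ring and its C4 methyl, which puts the hydroxyl trans to the C7 methyl; at reflux it reduces the methyl carbamate to the N-methyl group (carbamate-to-N-methyl reduction).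

Step 12
Reactants: 20 geranyl acetate
Product: 21 (2E,6E)-8-hydroxy-3,7-dimethylocta-2,6-dien-1-yl acetate
Conditions: SeO2 (cat.), t-BuOOH, salicylic acid (cat.), CH2Cl2, rt
Reagents that add atoms: tert-butyl hydroperoxide, CC(C)(C)OO (terminal oxidant; the oxygen is passed on by catalytic selenium dioxide, O=[Se]=O)
Why: Catalytic selenium dioxide allylic oxidation (ene reaction then 2,3-sigmatropic shift, Riley type) attacks the (E)-methyl of the terminal trisubstituted alkene selectively and gives the E allylic alcohol, while the acetate shields the other allylic oxygen.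

Step 13
Reactants: 21 (2E,6E)-8-hydroxy-3,7-dimethylocta-2,6-dien-1-yl acetate
Product: 22 (2E,6E)-2,6-dimethylocta-2,6-diene-1,8-diol
Conditions: K2CO3 (cat.), MeOH, rt
Reagents that add atoms: none
Why: Base-catalysed transesterification with methanol removes the acetate without touching either alkene.

Step 14
Reactants: 22 (2E,6E)-2,6-dimethylocta-2,6-diene-1,8-diol
Product: 25 (2E,6E)-2,6-dimethylocta-2,6-dienedial, via 8-hydroxygeranial 23 (not isolated), via 8-hydroxy-2,6-dimethyl enal 24 (not isolated)
Conditions: MnO2 (excess), CH2Cl2, rt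
Reagents that add atoms: none
Why: MnO2 oxidises allylic alcohols selectively to enals without over-oxidation and with retention of alkene geometry.

Step 15
Reactants: 25 (2E,6E)-2,6-dimethylocta-2,6-dienedial
Product: 28 (2E,6E)-2,6-dimethylocta-2,6-dienedioic acid, via 2,6-dimethyl oxo acid 26 (not isolated), via 3,7-dimethyl oxo acid 27 (not isolated)
Conditions: NaClO2, NaH2PO4, 2-methyl-2-butene, t-BuOH/H2O, 0 °C → rt
Reagents that add atoms: sodium chlorite (NaClO2), [Na+].[O-]Cl=O
Why: Pinnick oxidation converts enals to enoic acids under buffered conditions without isomerising or chlorinating the alkenes, the hypochlorous acid being taken up by the sacrificial alkene.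

Step 16
Reactants: 19 (4R,4aS,6S,7S,7aR)-2,4,7-trimethyloctahydro-1H-cyclopenta[c]pyridin-6-ol (2 equiv); 28 (2E,6E)-2,6-dimethylocta-2,6-dienedioic acid
Product: 31 bis[(4R,4aS,6R,7S,7aR)-2,4,7-trimethyloctahydro-1H-cyclopenta[c]pyridin-6-yl] (2E,6E)-2,6-dimethylocta-2,6-dienedioate, via C1-linked half-ester 29 (not isolated), via C8-linked half-ester 30 (not isolated)
Conditions: PPh3, DIAD, THF, 0 °C → rt
Reagents that add atoms: none
Why: In this twofold Mitsunobu esterification each alkoxyphosphonium ion is displaced by a carboxylate with SN2 inversion, turning the concave-face 6S alcohol into the 6R ester with oxygen on the convex face cis to the C7 methyl, a coupling mode that works for hindered cyclopentanols carrying a tertiary amine.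

**Compound list**

1 | furfurylamine | NCc1ccco1 | starting material
2 | methyl (furan-2-ylmethyl)carbamate | COC(=O)NCc1ccco1 | intermediate
3 | methyl [(3Z)-2,5-dioxopent-3-en-1-yl]carbamate (cis-enedione) | COC(=O)NCC(=O)/C=C\C=O | intermediate (not isolated)
4 | methyl 2-hydroxy-5-oxo-5,6-dihydropyridine-1(2H)-carboxylate (racemic) | COC(=O)N1CC(=O)C=CC1O | intermediate
5 | methyl 3-oxo-3,6-dihydropyridine-1(2H)-carboxylate | COC(=O)N1CC=CC(=O)C1 | intermediate
6 | 2-bromo-3-(trimethylsilyl)prop-1-ene | C=C(Br)C[Si](C)(C)C | starting material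
7 | acetaldehyde | CC=O | starting material
8 | [3-(trimethylsilyl)prop-1-en-2-yl]magnesium bromide | C=C([Mg]Br)C[Si](C)(C)C | intermediate (not isolated)
9 | 3-[(trimethylsilyl)methyl]but-3-en-2-ol (racemic) | CC(O)C(=C)C[Si](C)(C)C | intermediate
10 | 3-[(trimethylsilyl)methyl]but-3-en-2-yl acetate (racemic) | CC(OC(C)=O)C(=C)C[Si](C)(C)C | intermediate
11 | methyl (4aR,7S,7aS)-7-methyl-6-methylidene-4-oxooctahydro-2H-cyclopenta[c]pyridine-2-carboxylate | C=C1C[C@@H]2[C@@H](CN(C(=O)OC)CC2=O)[C@@H]1C | intermediate
12 | methyl (4R,4aR,7S,7aS)-4-hydroxy-4,7-dimethyl-6-methylideneoctahydro-2H-cyclopenta[c]pyridine-2-carboxylate | C=C1C[C@@H]2[C@@H](CN(C(=O)OC)C[C@]2(C)O)[C@@H]1C | intermediate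
13 | secondary ozonide of 12 (spiro-1,2,4-trioxolane at C6, both spiro epimers) | C1OOC2(O1)C[C@@H]3[C@@H](CN(C(=O)OC)C[C@]3(C)O)[C@@H]2C | intermediate (not isolated)
14 | methyl (4R,4aR,7S,7aR)-4-hydroxy-4,7-dimethyl-6-oxooctahydro-2H-cyclopenta[c]pyridine-2-carboxylate | O=C1C[C@@H]2[C@@H](CN(C(=O)OC)C[C@]2(C)O)[C@@H]1C | intermediate
15 | triethylammonium salt of the C4 N-(methoxycarbonyl)sulfamate ester of 14 | O=C1C[C@@H]2[C@@H](CN(C(=O)OC)C[C@]2(C)OS(=O)(=O)[N-]C(=O)OC)[C@@H]1C.CC[NH+](CC)CC | intermediate (not isolated)
16 | methyl (4aR,7S,7aR)-4,7-dimethyl-6-oxo-1,4a,5,6,7,7a-hexahydro-2H-cyclopenta[c]pyridine-2-carboxylate | O=C1C[C@@H]2[C@@H](CN(C(=O)OC)C=C2C)[C@@H]1C | intermediate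
17 | methyl (4R,4aS,7S,7aR)-4,7-dimethyl-6-oxooctahydro-2H-cyclopenta[c]pyridine-2-carboxylate | O=C1C[C@@H]2[C@@H](CN(C(=O)OC)C[C@@H]2C)[C@@H]1C | intermediate
18 | methyl (4R,4aS,6S,7S,7aR)-6-hydroxy-4,7-dimethyloctahydro-2H-cyclopenta[c]pyridine-2-carboxylate | O[C@H]1C[C@@H]2[C@@H](CN(C(=O)OC)C[C@@H]2C)[C@@H]1C | intermediate (not isolated)
19 | (4R,4aS,6S,7S,7aR)-2,4,7-trimethyloctahydro-1H-cyclopenta[c]pyridin-6-ol | O[C@H]1C[C@@H]2[C@@H](CN(C)C[C@@H]2C)[C@@H]1C | intermediate
20 | geranyl acetate | CC(=O)OC/C=C(\C)CCC=C(C)C | starting material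
21 | (2E,6E)-8-hydroxy-3,7-dimethylocta-2,6-dien-1-yl acetate | CC(=O)OC/C=C(\C)CC/C=C(\C)CO | intermediate
22 | (2E,6E)-2,6-dimethylocta-2,6-diene-1,8-diol | C/C(=C\CO)CC/C=C(\C)CO | intermediate
23 | (2E,6E)-8-hydroxy-3,7-dimethylocta-2,6-dienal | C/C(=C\C=O)CC/C=C(\C)CO | intermediate (not isolated)
24 | (2E,6E)-8-hydroxy-2,6-dimethylocta-2,6-dienal | C/C(=C\CO)CC/C=C(\C)C=O | intermediate (not isolated)
25 | (2E,6E)-2,6-dimethylocta-2,6-dienedial | C/C(=C\C=O)CC/C=C(\C)C=O | intermediate
26 | (2E,6E)-2,6-dimethyl-8-oxoocta-2,6-dienoic acid | C/C(=C\C=O)CC/C=C(\C)C(=O)O | intermediate (not isolated)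
27 | (2E,6E)-3,7-dimethyl-8-oxoocta-2,6-dienoic acid | C/C(=C\C(=O)O)CC/C=C(\C)C=O | intermediate (not isolated)
28 | (2E,6E)-2,6-dimethylocta-2,6-dienedioic acid | C/C(=C\C(=O)O)CC/C=C(\C)C(=O)O | intermediate
29 | (2E,6E)-3,7-dimethyl-8-oxo-8-{[(4R,4aS,6R,7S,7aR)-2,4,7-trimethyloctahydro-1H-cyclopenta[c]pyridin-6-yl]oxy}octa-2,6-dienoic acid | C/C(=C\C(=O)O)CC/C=C(\C)C(=O)O[C@@H]1C[C@@H]2[C@@H](CN(C)C[C@@H]2C)[C@@H]1C | intermediate (not isolated)
30 | (2E,6E)-2,6-dimethyl-8-oxo-8-{[(4R,4aS,6R,7S,7aR)-2,4,7-trimethyloctahydro-1H-cyclopenta[c]pyridin-6-yl]oxy}octa-2,6-dienoic acid | C/C(=C\C(=O)O[C@@H]1C[C@@H]2[C@@H](CN(C)C[C@@H]2C)[C@@H]1C)CC/C=C(\C)C(=O)O | intermediate (not isolated)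
31 | bis[(4R,4aS,6R,7S,7aR)-2,4,7-trimethyloctahydro-1H-cyclopenta[c]pyridin-6-yl] (2E,6E)-2,6-dimethylocta-2,6-dienedioate | C/C(=C\C(=O)O[C@@H]1C[C@@H]2[C@@H](CN(C)C[C@@H]2C)[C@@H]1C)CC/C=C(\C)C(=O)O[C@@H]1C[C@@H]2[C@@H](CN(C)C[C@@H]2C)[C@@H]1C | target

**Step count**

Total step count: 16.
Longest linear sequence: 10 steps (1, 2, 3, 6, 7, 8, 9, 10, 11, 16).

**Steps most likely to fail**

Step 6. The Michael addition of the zwitterion to a singly activated, enolisable enone may be slower than proton transfer from the acidic C2 methylene of 5, which quenches the donor, and the enantiofacial bias of the ligand may be modest on so small an acceptor. The fallback sets out from 5 and comes back at 11; it gives the acceptor a second, removable activating group. α-Iodination (I2, pyridine, CH2Cl2) should give methyl 4-iodo-3-oxo-3,6-dihydropyridine-1(2H)-carboxylate F1. Methoxycarbonylation (CO 1 atm, MeOH, Et3N, Pd(OAc)2, PPh3) then gives dimethyl 3-oxo-3,6-dihydropyridine-1,4(2H)-dicarboxylate F2, an alkylidene β-keto ester of the acceptor class on which this cycloaddition and its ligand-controlled form work best. Cycloaddition with 10 under the conditions of step 6 should give dimethyl (4aS,7S,7aS)-7-methyl-6-methylidene-4-oxohexahydro-1H-cyclopenta[c]pyridine-2,4a(3H)-dicarboxylate F3. Krapcho dealkoxycarbonylation (LiCl, wet DMSO, 130 °C) removes the angular ester, and protonation of the enol on the convex face should return cis-fused 11.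

Step 9. Regiocontrol in the elimination may be lost. Elimination into the C4 methyl group instead of the ring would do no harm, because hydrogenation in step 10 sets the same C4 centre from either alkene position. The damaging course is loss of hydrogen from C4a, which becomes possible if some C4 epimer of 14 is present (incomplete face selectivity in step 7) or if the sulfamate ionises (E1). That erases the ring-fusion centre and leaves a tetrasubstituted alkene that hydrogenates slowly and without face control. The fallback sets out from 14 and comes back at 17; it makes no alkene. Acylation with methyl chlorooxoacetate (ClCOCO2Me, DMAP, pyridine, CH2Cl2) gives the tertiary oxalate methyl (4R,4aR,7S,7aR)-4-[(methoxyoxalyl)oxy]-4,7-dimethyl-6-oxooctahydro-2H-cyclopenta[c]pyridine-2-carboxylate F4. Bu3SnH and AIBN in refluxing toluene (Barton–McCombie-type radical deoxygenation of a tertiary oxalate) generate the C4 radical, which should take hydrogen from the convex face just as the alkene does. DBU treatment as in step 10 then gives 17.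

Step 11. Facial selectivity in the hydride addition may be poor or reversed, because the convex face also carries the C7 methyl. Part or all of the alcohol would then have its hydroxyl on the convex face, and Mitsunobu inversion would give the wrong C6 ester. The fallback sets out from 17 and comes back at 31; it uses each epimer as it comes. The product of concave-face delivery, methyl (4R,4aS,6R,7S,7aR)-6-hydroxy-4,7-dimethyloctahydro-2H-cyclopenta[c]pyridine-2-carboxylate F5, is reduced on in the same flask to (4R,4aS,6R,7S,7aR)-2,4,7-trimethyloctahydro-1H-cyclopenta[c]pyridin-6-ol F6, which already has the C6 configuration of the target. After chromatographic separation from 19, this alcohol is esterified with retention (28, EDC·HCl, DMAP, CH2Cl2; Steglich esterification, through the same half-esters 29 and 30) to give 31. Any 19 goes through step 16, so both epimers converge on the target.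

Further compounds
F1 | step 6 | methyl 4-iodo-3-oxo-3,6-dihydropyridine-1(2H)-carboxylate | COC(=O)N1CC=C(I)C(=O)C1
F2 | step 6 | dimethyl 3-oxo-3,6-dihydropyridine-1,4(2H)-dicarboxylate | COC(=O)N1CC=C(C(=O)OC)C(=O)C1
F3 | step 6 | dimethyl (4aS,7S,7aS)-7-methyl-6-methylidene-4-oxohexahydro-1H-cyclopenta[c]pyridine-2,4a(3H)-dicarboxylate | C=C1C[C@]2(C(=O)OC)[C@@H](CN(C(=O)OC)CC2=O)[C@@H]1C
F4 | step 9 | methyl (4R,4aR,7S,7aR)-4-[(methoxyoxalyl)oxy]-4,7-dimethyl-6-oxooctahydro-2H-cyclopenta[c]pyridine-2-carboxylate | O=C1C[C@@H]2[C@@H](CN(C(=O)OC)C[C@]2(C)OC(=O)C(=O)OC)[C@@H]1C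
F5 | step 11 | methyl (4R,4aS,6R,7S,7aR)-6-hydroxy-4,7-dimethyloctahydro-2H-cyclopenta[c]pyridine-2-carboxylate | O[C@@H]1C[C@@H]2[C@@H](CN(C(=O)OC)C[C@@H]2C)[C@@H]1C
F6 | step 11 | (4R,4aS,6R,7S,7aR)-2,4,7-trimethyloctahydro-1H-cyclopenta[c]pyridin-6-ol | O[C@@H]1C[C@@H]2[C@@H](CN(C)C[C@@H]2C)[C@@H]1C
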